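**Plan**

Numbering: quinone C1 is the carbonyl between methyl-bearing C2 and chain-bearing C6, C4 is the other carbonyl; the chain runs C1'–C16' from the ring.
Retrosynthesis: the C4 oxygen is removed first (2,6-disubstituted phenol to para-quinone; both ortho positions are blocked). The arene is then cut at C2–C3 and C4–C5, because C5=C6–C1(O)=C2 is the 2-silyloxy-1,3-diene of an α-methylene ethyl ketone and C3–C4 is an acetylene unit (ethynyl sulfone).
Further cuts: C6–C1' (allylic alkylation, then methylenation to create C5), C9'–C10' (B-alkyl Suzuki coupling) and C11'–C12' (iodo-aldol coupling).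
Forward: the chain is assembled first from geranyl acetate (C1'–C9') and an iodo diol (C10'–C16'), the four-carbon ring unit is attached at C1', and the ring is closed last by one cycloaddition–aromatisation.
Stereochemistry: 12'R comes from a catalyst-controlled aldol addition to 4-methylpent-3-enal; the C10'=C11' geometry from a Z-iodoacrylate carried through a stereoretentive coupling; 2'E and 6'E from geranyl acetate.

Key step: step 11

Remark: the oxazaborolidinium-catalysed coupling in step 5 is assumed to follow the usual facial preference of this catalyst class (Si-face attack on the bound aldehyde with the (S)-catalyst); if the sense proves opposite, the (R)-catalyst is used.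

**Route**

Step 1
Reactants: 1 geranyl acetate
Product: 2 (2E,6E)-8-hydroxy-3,7-dimethylocta-2,6-dien-1-yl acetate
Conditions: SeO2 (cat.), t-BuOOH, salicylic acid (cat.), CH2Cl2, rt
Reagents that add atoms: tert-butyl hydroperoxide, CC(C)(C)OO
Why: SeO2/t-BuOOH allylic oxidation (ene reaction, then [2,3]-shift) should attack the E-methyl of the electron-rich terminal alkene, the acetate deactivating the proximal alkene.

Step 2
Reactants: 2 (2E,6E)-8-hydroxy-3,7-dimethylocta-2,6-dien-1-yl acetate
Product: 3 (2E,6E)-3,7-dimethyl-8-oxoocta-2,6-dien-1-yl acetate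
Conditions: TEMPO (cat.), PhI(OAc)2, CH2Cl2, rt
Reagents that add atoms: none
Why: Oxoammonium oxidation of the primary allylic alcohol should stop at the enal and leave the acetate and the E geometry untouched.

Step 3
Reactants: 3 (2E,6E)-3,7-dimethyl-8-oxoocta-2,6-dien-1-yl acetate
Product: 4 (2E,6E)-3,7-dimethylnona-2,6,8-trien-1-yl acetate
Conditions: Ph3PCH3Br, NaN(SiMe3)2, THF, −78 → 0 °C
Reagents that add atoms: methyltriphenylphosphonium bromide, C[P+](c1ccccc1)(c1ccccc1)c1ccccc1.[Br-]
Why: Wittig methylenation of the aldehyde is much faster than attack of the ylide on the acetate at low temperature and should give the terminal 1,3-diene without touching the trisubstituted alkenes.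

Step 4
Reactants: 5 4-methylpent-3-en-1-ol
Product: 6 4-methylpent-3-enal
Conditions: Dess–Martin periodinane, NaHCO3, CH2Cl2, 0 °C; used as a solution
Reagents that add atoms: none
Why: Buffered Dess–Martin oxidation should give the β,γ-unsaturated aldehyde without acid- or base-induced migration of the double bond into conjugation.

Step 5
Reactants: 6 4-methylpent-3-enal; 7 ethyl propiolate
Product: 10 ethyl (2Z)-2-[(1R)-1-hydroxy-4-methylpent-3-en-1-yl]-3-iodoprop-2-enoate, via silyl iodoallenolate 8 (not isolated), via aldol silyl ether 9 (not isolated)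
Conditions: Me3SiI, (S)-B-o-tolyl oxazaborolidinium triflimide from (S)-α,α-diphenylprolinol (20 mol %), CH2Cl2, −78 °C; then 1 M HCl, THF
Reagents that add atoms: iodotrimethylsilane, C[Si](C)(C)I
Why: Iodide conjugate addition to the propiolate gives the silyl β-iodoallenolate, whose Mukaiyama-type aldol addition (β-iodo Morita–Baylis–Hillman reaction) to the Lewis-acid-bound aldehyde should occur on the Si face to set the R carbinol, attack anti to iodine at −78 °C giving the Z iodoacrylate.

Step 6
Reactants: 10 ethyl (2Z)-2-[(1R)-1-hydroxy-4-methylpent-3-en-1-yl]-3-iodoprop-2-enoate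
Product: 11 (2E,3R)-2-(iodomethylidene)-6-methylhept-5-ene-1,3-diol
Conditions: i-Bu2AlH (3.5 equiv), CH2Cl2, −78 → −20 °C; aq. potassium sodium tartrate
Reagents that add atoms: none
Why: i-Bu2AlH should reduce the conjugated ester 1,2 to the allylic alcohol without touching the vinyl iodide or its geometry (the descriptor changes to E only through CIP priorities).

Step 7
Reactants: 4 (2E,6E)-3,7-dimethylnona-2,6,8-trien-1-yl acetate; 11 (2E,3R)-2-(iodomethylidene)-6-methylhept-5-ene-1,3-diol
Product: 13 (2E,6E,10E,12R)-12-hydroxy-11-(hydroxymethyl)-3,7,15-trimethylhexadeca-2,6,10,14-tetraen-1-yl acetate, via alkylborane 12 (not isolated)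
Conditions: 9-BBN, THF, 0 °C → rt; then 11, PdCl2(dppf) (5 mol %), AsPh3, Cs2CO3, DMF/H2O, rt
Reagents that add atoms: none
Why: 9-BBN should hydroborate only the monosubstituted terminal alkene of the diene (boron on the terminal carbon), and the B-alkyl Suzuki–Miyaura coupling proceeds with retention at the vinyl iodide and tolerates the free diol, oxidative addition of zerovalent palladium to the vinyl iodide at rt outpacing ionisation of the allylic acetate.

Step 8
Reactants: 13 (2E,6E,10E,12R)-12-hydroxy-11-(hydroxymethyl)-3,7,15-trimethylhexadeca-2,6,10,14-tetraen-1-yl acetate; 14 diethyl (2-oxobutyl)phosphonate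
Product: 15 diethyl [(6E,10E,14E,16R)-16-hydroxy-15-(hydroxymethyl)-7,11,19-trimethyl-3-oxoicosa-6,10,14,18-tetraen-4-yl]phosphonate (C4 epimers)
Conditions: 14 (2.5 equiv), NaH, THF, 0 °C; then 13, Pd(PPh3)4 (5 mol %), THF, rt
Reagents that add atoms: none
Why: In this Tsuji–Trost allylic alkylation zerovalent palladium should ionise only the primary allylic acetate, and the bulky, soft phosphonate-stabilised enolate attacks the unsubstituted terminus of the π-allyl complex with the 2E geometry kept; the unactivated allylic alcohols do not ionise.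

Step 9
Reactants: 15 diethyl [(6E,10E,14E,16R)-16-hydroxy-15-(hydroxymethyl)-7,11,19-trimethyl-3-oxoicosa-6,10,14,18-tetraen-4-yl]phosphonate
Product: 16 (6E,10E,14E,16R)-16-hydroxy-15-(hydroxymethyl)-7,11,19-trimethyl-4-methylideneicosa-6,10,14,18-tetraen-3-one
Conditions: 37 % aq. HCHO, K2CO3, THF/H2O, rt
Reagents that add atoms: formaldehyde, C=O
Why: Horner–Wadsworth–Emmons olefination of the α-substituted β-ketophosphonate with formaldehyde should give the α-methylene ketone regiospecifically under conditions mild enough for the free diol.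

Step 10
Reactants: 16 (6E,10E,14E,16R)-16-hydroxy-15-(hydroxymethyl)-7,11,19-trimethyl-4-methylideneicosa-6,10,14,18-tetraen-3-one
Product: 17 (2Z,6E,10E,14E,16R)-7,11,19-trimethyl-4-methylidene-3,16-bis(trimethylsilyloxy)-15-[(trimethylsilyloxy)methyl]icosa-2,6,10,14,18-pentaene
Conditions: Me3SiOTf (3.6 equiv), Et3N (6 equiv), CH2Cl2, −78 → 0 °C; pentane, cold aq. NaHCO3; used crude
Reagents that add atoms: trimethylsilyl trifluoromethanesulfonate, C[Si](C)(C)OS(=O)(=O)C(F)(F)F
Why: Soft enolisation should silylate both hydroxyls and the only enolisable position (the ethyl CH2), allylic 1,3-strain with the branched C6 substituent favouring the Z silyl enol ether whose methyl points outward in the s-cis diene.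

Step 11
Reactants: 17 (2Z,6E,10E,14E,16R)-7,11,19-trimethyl-4-methylidene-3,16-bis(trimethylsilyloxy)-15-[(trimethylsilyloxy)methyl]icosa-2,6,10,14,18-pentaene; 18 ethynyl p-tolyl sulfone
Product: 21 2-[(2E,6E,10E,12R)-12-hydroxy-11-(hydroxymethyl)-3,7,15-trimethylhexadeca-2,6,10,14-tetraen-1-yl]-6-methylphenol, via sulfonyl cyclohexadiene 19 (not isolated), via aryl silyl ether 20 (not isolated)
Conditions: 18 (1.3 equiv), toluene, 60 °C; then DBU, rt → 50 °C; then K2CO3 (cat.), MeOH, rt
Reagents that add atoms: none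
Why: A thermal Diels–Alder reaction of the electron-rich 2-silyloxydiene C5=C6–C1(OSi)=C2 with the alkynyl sulfone (an acetylene equivalent at the arene oxidation level) forms C2–C3 and C4–C5 in one concerted suprafacial event, closing the six-membered carbocycle by intermolecular [4+2] cycloaddition and not by an exo or endo cyclisation. DBU should then isomerise the 1-sulfonylcyclohexa-1,4-diene to the allylic sulfone and expel p-toluenesulfinate, driven by aromatisation, and methanolysis frees the phenol and the diol. The closest known reaction type is the Diels–Alder reaction of silyloxydienes with ethynyl sulfones followed by base-induced loss of sulfinic acid. The only new stereocentre (C2 of the cycloadduct) is erased on aromatisation, so both regioisomeric adducts and both C2 epimers converge on the one phenol, the placement of methyl and chain being fixed by the diene skeleton. The selectivity required is chemoselectivity for the diene over the four trisubstituted chain alkenes, secured by the high HOMO of the silyloxydiene and its 2,3-disubstitution, which enforces the s-cis geometry.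

Step 12
Reactants: 21 2-[(2E,6E,10E,12R)-12-hydroxy-11-(hydroxymethyl)-3,7,15-trimethylhexadeca-2,6,10,14-tetraen-1-yl]-6-methylphenol
Product: 22 2-[(2E,6E,10E,12R)-12-hydroxy-11-(hydroxymethyl)-3,7,15-trimethylhexadeca-2,6,10,14-tetraen-1-yl]-6-methylcyclohexa-2,5-diene-1,4-dione (CNP0201434.1)
Conditions: (KSO3)2NO (2.5 equiv), KH2PO4 buffer, acetone/H2O, rt
Reagents that add atoms: Fremy's salt (potassium nitrosodisulfonate), [K+].[K+].[O]N(S(=O)(=O)[O-])S(=O)(=O)[O-]
Why: In this Teuber oxidation the phenoxyl radical is trapped by a second equivalent of the nitroxide at C4, the only free position carrying spin density because both ortho positions are blocked, which should give the para-quinone without affecting alkenes or alcohols.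

**Compound list**

1 | geranyl acetate, (2E)-3,7-dimethylocta-2,6-dien-1-yl acetate | CC(C)=CCC/C(C)=C/COC(C)=O | starting material
2 | (2E,6E)-8-hydroxy-3,7-dimethylocta-2,6-dien-1-yl acetate | OC/C(C)=C/CC/C(C)=C/COC(C)=O | intermediate
3 | (2E,6E)-3,7-dimethyl-8-oxoocta-2,6-dien-1-yl acetate | O=C/C(C)=C/CC/C(C)=C/COC(C)=O | intermediate
4 | (2E,6E)-3,7-dimethylnona-2,6,8-trien-1-yl acetate | C=C/C(C)=C/CC/C(C)=C/COC(C)=O | intermediate
5 | 4-methylpent-3-en-1-ol | CC(C)=CCCO | starting material
6 | 4-methylpent-3-enal | CC(C)=CCC=O | intermediate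
7 | ethyl propiolate | C#CC(=O)OCC | starting material
8 | (1-ethoxy-3-iodopropa-1,2-dien-1-yl)oxy(trimethyl)silane | CCOC(O[Si](C)(C)C)=C=CI | intermediate
9 | ethyl (2Z)-3-iodo-2-[(1R)-4-methyl-1-(trimethylsilyloxy)pent-3-en-1-yl]prop-2-enoate | CC(C)=CC[C@@H](O[Si](C)(C)C)/C(=C/I)C(=O)OCC | intermediate
10 | ethyl (2Z)-2-[(1R)-1-hydroxy-4-methylpent-3-en-1-yl]-3-iodoprop-2-enoate | CC(C)=CC[C@@H](O)/C(=C/I)C(=O)OCC | intermediate
11 | (2E,3R)-2-(iodomethylidene)-6-methylhept-5-ene-1,3-diol (iodine cis to CH2OH) | CC(C)=CC[C@@H](O)/C(=C/I)CO | intermediate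
12 | (2E,6E)-9-(9-borabicyclo[3.3.1]nonan-9-yl)-3,7-dimethylnona-2,6-dien-1-yl acetate | B1(CC/C(C)=C/CC/C(C)=C/COC(C)=O)C2CCCC1CCC2 | intermediate
13 | (2E,6E,10E,12R)-12-hydroxy-11-(hydroxymethyl)-3,7,15-trimethylhexadeca-2,6,10,14-tetraen-1-yl acetate | CC(C)=CC[C@@H](O)/C(=C/CC/C(C)=C/CC/C(C)=C/COC(C)=O)CO | intermediate
14 | diethyl (2-oxobutyl)phosphonate | CCC(=O)CP(=O)(OCC)OCC | starting material
15 | diethyl [(6E,10E,14E,16R)-16-hydroxy-15-(hydroxymethyl)-7,11,19-trimethyl-3-oxoicosa-6,10,14,18-tetraen-4-yl]phosphonate (C4 epimers) | CC(C)=CC[C@@H](O)/C(=C/CC/C(C)=C/CC/C(C)=C/CC(C(=O)CC)P(=O)(OCC)OCC)CO | intermediate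
16 | (6E,10E,14E,16R)-16-hydroxy-15-(hydroxymethyl)-7,11,19-trimethyl-4-methylideneicosa-6,10,14,18-tetraen-3-one | CC(C)=CC[C@@H](O)/C(=C/CC/C(C)=C/CC/C(C)=C/CC(=C)C(=O)CC)CO | intermediate
17 | (2Z,6E,10E,14E,16R)-7,11,19-trimethyl-4-methylidene-3,16-bis(trimethylsilyloxy)-15-[(trimethylsilyloxy)methyl]icosa-2,6,10,14,18-pentaene | CC(C)=CC[C@@H](O[Si](C)(C)C)/C(=C/CC/C(C)=C/CC/C(C)=C/CC(=C)/C(O[Si](C)(C)C)=C/C)CO[Si](C)(C)C | intermediate
18 | ethynyl p-tolyl sulfone, 1-(ethynylsulfonyl)-4-methylbenzene | C#CS(=O)(=O)c1ccc(C)cc1 | starting material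
19 | cyclohexa-1,4-diene cycloadduct: C1–OSiMe3, C2(H)–CH3, C3=C4 with p-tolylsulfonyl on C4, C5H2, C6 bearing the bis-silylated chain (major regioisomer, C2 epimers) | CC(C)=CC[C@@H](O[Si](C)(C)C)/C(=C/CC/C(C)=C/CC/C(C)=C/CC1=C(O[Si](C)(C)C)C(C)C=C(S(=O)(=O)c2ccc(C)cc2)C1)CO[Si](C)(C)C | intermediate
20 | tris(trimethylsilyl) ether of 21 (aryl O-silyl, 11'-CH2O-silyl, 12'-O-silyl) | CC(C)=CC[C@@H](O[Si](C)(C)C)/C(=C/CC/C(C)=C/CC/C(C)=C/Cc1cccc(C)c1O[Si](C)(C)C)CO[Si](C)(C)C | intermediate
21 | 2-[(2E,6E,10E,12R)-12-hydroxy-11-(hydroxymethyl)-3,7,15-trimethylhexadeca-2,6,10,14-tetraen-1-yl]-6-methylphenol | CC(C)=CC[C@@H](O)/C(=C/CC/C(C)=C/CC/C(C)=C/Cc1cccc(C)c1O)CO | intermediate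
22 | 2-[(2E,6E,10E,12R)-12-hydroxy-11-(hydroxymethyl)-3,7,15-trimethylhexadeca-2,6,10,14-tetraen-1-yl]-6-methylcyclohexa-2,5-diene-1,4-dione | CC(C)=CC[C@@H](O)/C(=C/CC/C(C)=C/CC/C(C)=C/CC1=CC(=O)C=C(C)C1=O)CO | target

**Step count**

Total steps: 12. Longest linear sequence: 9 (steps 1, 2, 3, 7, 8, 9, 10, 11, 12; the branch through steps 4–6 is equally long).

**Steps most likely to fail**

Step 11. The process at risk is the aromatisation: loss of p-toluenesulfinate from the cyclohexadienyl sulfone may stall, or the alkynyl sulfone may be consumed by ene-type addition to chain alkenes before it finds the diene. The fallback sets out from 17 and comes back at 22. Cycloaddition of 17 with 3-butyn-2-one (toluene, 80 °C) should give the acetyl cyclohexadiene F7, with the acetyl group on C4 as directed by the silyloxy group. DDQ (CH2Cl2, 0 °C) dehydrogenates it to the silylated aryl ketone F8, and K2CO3 in MeOH frees the hydroxy acetophenone F9. Dakin oxidation (H2O2, NaOH, THF/H2O, 0 °C, under argon, Na2S2O4 work-up) turns the para-acetyl group into the hydroxyl of the hydroquinone F10, and Ag2O in Et2O oxidises this to 22. Aromatisation is then oxidative and no elimination is needed.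

Step 5. The process at risk is facial selection at the aldehyde carbonyl (insufficient or reversed enantioselectivity with this unbranched β,γ-unsaturated aldehyde). The fallback sets out from 6 and 7 and comes back at 11. MgI2 in CH2Cl2 at 0 °C couples 6 and 7 without a chiral catalyst to the racemic Z-iodo hydroxy ester F1. Acylative kinetic resolution with Burkholderia cepacia lipase and vinyl acetate (hexane/t-BuOMe, 30 °C, stopped near half conversion) should, by the empirical size rule for lipase acylation of secondary alcohols, acylate the R enantiomer to the acetate F2, which is separated from the unreacted S alcohol. i-Bu2AlH then reduces both ester groups of F2 and gives 11.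

Step 8. The process at risk is loss of the 2E geometry by syn–anti isomerisation of the π-allyl palladium complex, or attack at its tertiary terminus. The fallback sets out from 13 and comes back at 15. 2,2-Dimethoxypropane and PPTS convert 13 into the acetonide acetate F3; K2CO3 in MeOH gives the allylic alcohol F4; CBr4 and PPh3 give the allylic bromide F5. Direct SN2 alkylation of the sodium enolate of 14 (NaH, THF/DMF, 0 °C) with F5 gives the acetonide phosphonate F6 with the alkene geometry untouched, and PPTS in MeOH removes the acetonide to give 15.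

Further compounds
F1 | step 5 | ethyl (2Z)-2-(1-hydroxy-4-methylpent-3-en-1-yl)-3-iodoprop-2-enoate, racemate | CC(C)=CCC(O)/C(=C/I)C(=O)OCC
F2 | step 5 | ethyl (2Z)-2-[(1R)-1-acetoxy-4-methylpent-3-en-1-yl]-3-iodoprop-2-enoate | CC(C)=CC[C@@H](OC(C)=O)/C(=C/I)C(=O)OCC
F3 | step 8 | acetonide of 13 (2,2-dimethyl-1,3-dioxane across 11'-CH2OH and 12'-OH), allylic acetate | CC(C)=CC[C@@H](OC(C)(C)OC1)/C1=C/CC/C(C)=C/CC/C(C)=C/COC(C)=O
F4 | step 8 | acetonide allylic alcohol | CC(C)=CC[C@@H](OC(C)(C)OC1)/C1=C/CC/C(C)=C/CC/C(C)=C/CO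
F5 | step 8 | acetonide allylic bromide | CC(C)=CC[C@@H](OC(C)(C)OC1)/C1=C/CC/C(C)=C/CC/C(C)=C/CBr
F6 | step 8 | acetonide of 15 | CC(C)=CC[C@@H](OC(C)(C)OC1)/C1=C/CC/C(C)=C/CC/C(C)=C/CC(C(=O)CC)P(=O)(OCC)OCC
F7 | step 11 | cyclohexa-1,4-diene cycloadduct with acetyl on C4, otherwise as 19 | CC(C)=CC[C@@H](O[Si](C)(C)C)/C(=C/CC/C(C)=C/CC/C(C)=C/CC1=C(O[Si](C)(C)C)C(C)C=C(C(C)=O)C1)CO[Si](C)(C)C
F8 | step 11 | tris(trimethylsilyl) ether of F9 | CC(C)=CC[C@@H](O[Si](C)(C)C)/C(=C/CC/C(C)=C/CC/C(C)=C/Cc1cc(C(C)=O)cc(C)c1O[Si](C)(C)C)CO[Si](C)(C)C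
F9 | step 11 | 1-{4-hydroxy-3-[(2E,6E,10E,12R)-12-hydroxy-11-(hydroxymethyl)-3,7,15-trimethylhexadeca-2,6,10,14-tetraen-1-yl]-5-methylphenyl}ethanone | CC(C)=CC[C@@H](O)/C(=C/CC/C(C)=C/CC/C(C)=C/Cc1cc(C(C)=O)cc(C)c1O)CO
F10 | step 11 | 2-[(2E,6E,10E,12R)-12-hydroxy-11-(hydroxymethyl)-3,7,15-trimethylhexadeca-2,6,10,14-tetraen-1-yl]-6-methylbenzene-1,4-diol | CC(C)=CC[C@@H](O)/C(=C/CC/C(C)=C/CC/C(C)=C/Cc1cc(O)cc(C)c1O)CO
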